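Start with the acid.

    electrophile + nucleophile → acid set free + target (k1 = 13 L mol⁻¹ h⁻¹)
    nucleophile + acid set free ⇌ protonated nucleophile, settled at all times (K2 = 260 L mol⁻¹)
    2 nucleophile → homo dimer (k3 = 0.032 L mol⁻¹ h⁻¹)
    acid set free + target → side product (k4 = 1.0 L mol⁻¹ h⁻¹)
    crystals ⇌ acid set free, rate k5*(cs5 - [acid set free]) while solid is left; crystals form when [acid set free] > cs5 (cs5 = 0.15 M, k5 = 13 h⁻¹)

electrophile 0.30 M; time 8.0 d

1. the concentration of nucleophile at which the part of the electrophile that has reacted at 8.0 d is just 80%, in M

- amounts and yields of acid set free count crystals too
- two of one species on the left: rate k times its square, two consumed each time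
- given per volume of solution although it is solid: crystals
- the amount of nucleophile is what is sought; it is there from the start
- run time (flask): 8.0 d

Each electrophile that reacts takes one nucleophile, so I make nucleophile the limiting reagent and first guess a charge of 0.240 M, provided the run is long enough. The acid set free ties up nucleophile as protonated nucleophile. Crystals form above 0.15 M, so I take that as the worst free acid, and then one part in 40.0 of the unreacted nucleophile, free and protonated counted together, is free. With 0.0600 M electrophile left near the end, that pool decays pseudo-first-order with time constant 2.14 d. Dividing the run time by it gives n = 3.74, the number of worst-case time constants the run holds for using up the last nucleophile. Because n is larger than one, I commit to 0.240 M. As a test of that one number, with the charge I guess, the dimer step at the start uses nucleophile at 0.00394 of the rate of the main step, and the side product step has no nucleophile on its left-hand side.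

The forecast gives 0.2403 M, on the ground that “Conversion is thus limited by stoichiometry”.

The simulation gives 0.240 M. In this flask the main step ran while free nucleophile was there, the half-life of nucleophile by that step being 0.30 h at 0.0230 d, shorter than the run, and it had 98% of its turnover up to 8.0 d behind it after 1.60 d. The side product step ran while acid set free and target stood together, reaching 58% of its turnover up to 8.0 d after 0.800 d, and free nucleophile stood at 0% of its charge at 8.00 d. In a second flask charged with 0.192 M nucleophile, n reckoned on the electrophile left at 8.0 d is 6.74, the ratio of nucleophile to electrophile charged is 64.1%, and the part of the electrophile reacted at 8.0 d is 64.0%.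

(The rate constants come from no measurement; the result is computed.)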